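## The problem

The target, 2,3,4,6-tetrabromo-1H-indole (11), is a flat, achiral benzo-fused pyrrole with no stereocenter, so the difficulty is purely regiochemical: four C–Br bonds must sit at C2, C3, C4 and C6, while C5, C7 and N1 keep their hydrogens. The benzene-ring bromines at C4 and C6 are meta to each other and cannot be placed by electrophilic bromination of an indole, which attacks the pyrrole ring first; they have to come with the arene. Of the pyrrole bromines, C3–Br is easy because C3 is the enamine carbon. C2–Br on an N–H indole is the hard bond, since the usual answer (N-protection, C2 metalation, bromine quench) clashes with aryl bromides that undergo halogen–metal exchange or halogen migration. The aryl C–Br bonds also rule out zerovalent palladium, hydrogenolysis and dissolving metals, and 2-bromoindoles themselves dislike acid and excess oxidant. The enabling feature is an isomer relationship: if the C2–C3 bond of 2,4,6-tribromoindole (10) is opened and the C2 bromine is moved to C3, then N1 and C2 become an isocyanide on C7a and C3 becomes a bromomethyl group on C3a. The pyrrole ring and the C2–Br bond can therefore form together by isomerization of benzylic bromide 8, with no external bromine source, no base and no protecting group on nitrogen.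

## Retrosynthesis

**C3–Br.** The last bond cut is C3–Br of 11, which leads back to 2,4,6-tribromo-1H-indole (10). C3 is the only nucleophilic carbon left in 10, so the forward step is a one-equivalent electrophilic bromination. Cutting C2–Br last instead would leave the harder problem for the end.

**C2–C3 with bromine shift.** Indole 10 is the aromatic tautomer of 2,4,6-tribromo-3H-indole (9), a cyclic imidoyl bromide. Cutting C2–C3 of 9 and returning the bromine to C3 gives 1,5-dibromo-2-(bromomethyl)-3-isocyanobenzene (8). Compared with closing N1–C2 or N1–C7a, this cut needs no nitrogen protecting group and no later functionalization at C2. The precursor is a simple trisubstituted benzyl bromide. The forward reaction must generate the benzylic radical from the weakest C–Br bond only, close it onto the isocyanide carbon, and pass bromine on to the imidoyl radical in a chain.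

**Benzylic C–Br to C–O.** A benzylic bromide cannot be carried past an aniline or a formamide, which would alkylate intramolecularly. It also cannot be installed by radical bromination next to an isocyanide, which adds bromine. The bromide is therefore made last, from (2,4-dibromo-6-isocyanophenyl)methanol (7), and the alcohol is unmasked from acetate 6. The forward steps are a mild transesterification and an Appel reaction, both compatible with an isocyanide.

**Isocyanide to amine.** Isocyanide 6 is cut at the N≡C unit back to formamide 5 and then to aniline 4. The formyl carbon is the future C2. Dehydration with POCl3 and a tertiary amine is the standard forward step, and the ester and aryl bromides are inert to it.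

**Back to the nitrotoluene.** Aniline 4 comes from nitro ester 3 by chemoselective reduction. Ester 3 comes from benzylic bromide 2 by acetate displacement, and 2 comes from 1,5-dibromo-2-methyl-3-nitrobenzene (1) by benzylic bromination. Compound 1 already carries every ring substituent in the correct place: its two bromines become C4–Br and C6–Br, the methyl carbon becomes C3, and the nitro nitrogen becomes N1.

## Roads not taken

Alternative 1: The cut runs through the benzene ring at C3a–C7a and C4–C5. Methyl (5-bromopyridazin-3-yl)(4-bromobut-3-yn-1-yl)carbamate A1 would be heated so that the tethered bromoalkyne adds across the pyridazine in an intramolecular Diels–Alder reaction. Loss of N2 would leave methyl 4,6-dibromoindoline-1-carboxylate A2.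
- Merits: the reaction class is established, and the two bromines are placed regiospecifically by the two halves of A1.
- Weak points: a pyridazine is a sluggish diene and needs high temperature, which the bromoalkyne of A1 may not survive. The heteroaromatic half of A1 is itself a multistep target. A2 still needs carbamate removal, dehydrogenation of the five-membered ring and both pyrrole brominations, so the hard C2–Br bond is untouched.
- Comparison: this road builds a benzene ring that can simply be bought as 1. Its advantage is a precedented key step, which the chosen plan lacks. The chosen plan sets against this that its key step ends one bromination from the target with C2–Br already in place.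

Alternative 2: The cut is N1–C2. N-[3,5-Dibromo-2-(2,2-dibromoethenyl)phenyl]-4-methylbenzenesulfonamide A3 would be treated with Cs2CO3 in warm DMF to close the ring and retain one vinylic bromine, giving 2,4,6-tribromo-1-(4-methylbenzenesulfonyl)-1H-indole A4. Removal of the sulfonyl group from A4 would give 10, and C3 bromination would finish the synthesis as in the chosen plan.
- Merits: the ring closure is a known, transition-metal-free reaction, and A4 is formed with C2–Br already in place, as in the chosen plan. A3 is reachable from 1 by oxidation of the methyl group to the aldehyde level, dibromo-olefination, nitro reduction and tosylation. The whole sequence to 11 is about eight steps, one fewer than the chosen plan.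
- Weak points: two of those steps install and remove the sulfonyl group. In A4 the C2 position is activated toward the same nucleophiles that cleave the sulfonamide, so the deprotection of A4 may cost the C2 bromine.
- Comparison: in security and length this road is at least the equal of the chosen plan. The chosen plan sets against it a nitrogen that is never protected, a ring closure under neutral conditions, and an isomerization that needs no reagent beyond an initiator.

Alternative 3: The cut is N1–C7a. 2,4-Dibromobenzaldehyde A5 would be condensed with ethyl azidoacetate A6 to give ethyl (2Z)-2-azido-3-(2,4-dibromophenyl)prop-2-enoate A7. Thermolysis of A7 in boiling xylene (Hemetsberger–Knittel reaction) would give ethyl 4,6-dibromo-1H-indole-2-carboxylate A8.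
- Merits: A5 and A6 are simple catalogue compounds, and nitrene insertion from A7 is regiochemically unambiguous because the second ortho position is blocked by bromine. On paper this is the shortest road: about five steps if the C2 carboxyl can be exchanged for bromine.
- Weak points: A8 carries an ester where a bromine is needed. After hydrolysis, the C2 carboxyl must be replaced by bromine through ipso-bromodecarboxylation on a strongly deactivated indole, or removed thermally and followed by a less selective double bromination. The azides A6 and A7 must also be handled in quantity.
- Comparison: this road is better in step count. The chosen plan sets against it that C2–Br is formed directly, not by substitution of a carboxyl group at the least nucleophilic pyrrole carbon, and that no azide is used.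

Key step: step 8

Assumption: nitroarene 1 is taken to be a catalogue compound, and the acetic formic anhydride of step 4 is made in the flask from formic acid and acetic anhydride just before use.

## Route

Step 1
Reactants: 1 1,5-dibromo-2-methyl-3-nitrobenzene
Product: 2 1,5-dibromo-2-(bromomethyl)-3-nitrobenzene
Conditions: NBS (1.1 equiv), AIBN (cat.), PhCF3, 95 °C
Reagents that add atoms: N-bromosuccinimide, O=C1CCC(=O)N1Br
Why: Wohl–Ziegler benzylic bromination; the methyl group is the only sp3 C–H site, the ring is too electron-poor for ionic bromination, and the two ortho substituents disfavour a second bromination at the same carbon.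

Step 2
Reactants: 2 1,5-dibromo-2-(bromomethyl)-3-nitrobenzene
Product: 3 (2,4-dibromo-6-nitrophenyl)methyl acetate
Conditions: KOAc (1.5 equiv), DMF, rt to 40 °C
Reagents that add atoms: potassium acetate, CC(=O)[O-].[K+]
Why: SN2 displacement of a primary benzylic bromide by acetate in a dipolar aprotic solvent; acetate is too weak a base to deprotonate the nitrobenzylic position, and the ester masks the oxygen through the next three steps.

Step 3
Reactants: 3 (2,4-dibromo-6-nitrophenyl)methyl acetate
Product: 4 (2-amino-4,6-dibromophenyl)methyl acetate
Conditions: Fe powder, AcOH, EtOH, 60 °C
Reagents that add atoms: none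
Why: Béchamp-type reduction by electron transfer from iron reduces the nitro group without touching aryl C–Br bonds or the benzylic ester; the temperature is kept moderate and 4 is formylated without storage to suppress O-to-N acetyl migration.

Step 4
Reactants: 4 (2-amino-4,6-dibromophenyl)methyl acetate
Product: 5 (2,4-dibromo-6-formamidophenyl)methyl acetate
Conditions: HCO2H, Ac2O, 50 °C, then 4, THF, 0 °C to rt
Reagents that add atoms: acetic formic anhydride, CC(=O)OC=O (made in the flask from formic acid, O=CO, and acetic anhydride, CC(=O)OC(C)=O)
Why: N-formylation of a weakly nucleophilic aniline with the mixed formic acetic anhydride, which transfers the formyl group because its formyl carbonyl is the less hindered and more electrophilic one.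

Step 5
Reactants: 5 (2,4-dibromo-6-formamidophenyl)methyl acetate
Product: 6 (2,4-dibromo-6-isocyanophenyl)methyl acetate
Conditions: POCl3 (1.2 equiv), Et3N (4 equiv), CH2Cl2, −20 to 0 °C; aq. Na2CO3 quench
Reagents that add atoms: none
Why: Dehydration of an N-aryl formamide to the isocyanide with POCl3 and a tertiary amine (Ugi isocyanide synthesis), by O-phosphorylation and base-induced elimination; the ester and aryl bromides are inert, and the basic medium protects the acid-labile isocyanide.

Step 6
Reactants: 6 (2,4-dibromo-6-isocyanophenyl)methyl acetate
Product: 7 (2,4-dibromo-6-isocyanophenyl)methanol
Conditions: K2CO3 (0.2 equiv), MeOH, 0 °C; pH 7 buffer quench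
Reagents that add atoms: none
Why: Base-catalysed transesterification of the acetate with methanol (Zemplén-type deacetylation); isocyanides tolerate mild base, and low temperature, catalytic K2CO3 and a buffered quench limit the time the free alkoxide spends next to the isocyanide.

Step 7
Reactants: 7 (2,4-dibromo-6-isocyanophenyl)methanol
Product: 8 1,5-dibromo-2-(bromomethyl)-3-isocyanobenzene
Conditions: CBr4 (1.2 equiv), PPh3 (1.2 equiv), CH2Cl2, 0 °C
Reagents that add atoms: tetrabromomethane, BrC(Br)(Br)Br
Why: Appel reaction: bromide displaces the alkoxyphosphonium ion of the primary benzylic alcohol under neutral conditions, which an isocyanide tolerates since the same reagent class serves to prepare isocyanides; 8 is passed quickly through base-washed silica, kept cold and used at once.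

Step 8
Reactants: 8 1,5-dibromo-2-(bromomethyl)-3-isocyanobenzene
Product: 10 2,4,6-tribromo-1H-indole, via 2,4,6-tribromo-3H-indole 9 (not isolated)
Conditions: (Bu3Sn)2 (0.1 equiv), hν (sunlamp, Pyrex), degassed PhH (0.01 M), 80 °C
Reagents that add atoms: none
Why: Proposed new method: photolysis of (Bu3Sn)2 gives stannyl radicals that abstract the benzylic bromine of 8 far more readily than an aryl bromine, and the benzylic radical adds to the carbon of the ortho isocyanide, forming C2–C3 and closing the pyrrole ring in a 5-endo-dig mode. The resulting cyclic σ-imidoyl radical takes bromine from the weak benzylic C–Br bond of a second molecule of 8, which gives the 2-bromo-3H-indole 9 and a new benzylic radical, so tin is needed only for initiation. Tautomerization of 9 to the aromatic 1H-indole 10 is downhill and makes the isomerization irreversible. The closest known reaction types are stannyl-radical cyclizations of 2-alkenylaryl isocyanides to indoles, halogen atom-transfer additions of alkyl halides to isocyanides, and the base-induced closure of ortho-tolyl isocyanides, which shows that the benzylic carbon can reach the isocyanide carbon. No stereocenter is formed. The step needs selectivity for the benzylic over the aryl C–Br bonds, which the large difference in bond strength and the absence of any hydrogen donor should secure, and it needs ring closure to outrun addition of the benzylic radical to a second isocyanide, which the ortho placement of the two groups and high dilution favour. A polar 1,1-insertion of the isocyanide carbon into the same benzylic C–Br bond, should it compete, would lead to the same 9 and would not divert material.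

Step 9
Reactants: 10 2,4,6-tribromo-1H-indole
Product: 11 2,3,4,6-tetrabromo-1H-indole
Conditions: NBS (1.0 equiv), DMF, 0 °C, dark
Reagents that add atoms: N-bromosuccinimide, O=C1CCC(=O)N1Br
Why: Electrophilic aromatic bromination at C3, the enamine-type and only activated carbon left in 10; the three bromines deactivate the benzene ring, so one equivalent of NBS at low temperature should stop at the tetrabromide.

## Compound list

1 | 1,5-dibromo-2-methyl-3-nitrobenzene | Cc1c(Br)cc(Br)cc1[N+](=O)[O-] | starting material
2 | 1,5-dibromo-2-(bromomethyl)-3-nitrobenzene | BrCc1c(Br)cc(Br)cc1[N+](=O)[O-] | intermediate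
3 | (2,4-dibromo-6-nitrophenyl)methyl acetate | CC(=O)OCc1c(Br)cc(Br)cc1[N+](=O)[O-] | intermediate
4 | (2-amino-4,6-dibromophenyl)methyl acetate | CC(=O)OCc1c(Br)cc(Br)cc1N | intermediate
5 | (2,4-dibromo-6-formamidophenyl)methyl acetate | CC(=O)OCc1c(Br)cc(Br)cc1NC=O | intermediate
6 | (2,4-dibromo-6-isocyanophenyl)methyl acetate | CC(=O)OCc1c(Br)cc(Br)cc1[N+]#[C-] | intermediate
7 | (2,4-dibromo-6-isocyanophenyl)methanol | OCc1c(Br)cc(Br)cc1[N+]#[C-] | intermediate
8 | 1,5-dibromo-2-(bromomethyl)-3-isocyanobenzene | [C-]#[N+]c1cc(Br)cc(Br)c1CBr | intermediate
9 | 2,4,6-tribromo-3H-indole | BrC1=Nc2cc(Br)cc(Br)c2C1 | intermediate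
10 | 2,4,6-tribromo-1H-indole | Brc1cc2c(Br)cc(Br)cc2[nH]1 | intermediate
11 | 2,3,4,6-tetrabromo-1H-indole | Brc1cc(Br)c2c(Br)c(Br)[nH]c2c1 | target

## Step count and least certain steps

Total: 9 steps. Longest linear sequence: 9 steps (1 to 11).

**Step 8 (key step, new method).** The chain may fail to propagate. Bromine transfer from a benzylic C–Br bond to the cyclic imidoyl radical may be slow, or the 5-endo closure may be reversible. Dimerization of benzylic radicals and intermolecular radical addition to the isocyanide would then consume the substrate. The fallback uses known chemistry, sets out from 1 and comes back at 10. Reissert condensation of 1 with diethyl oxalate and KOEt should give ethyl 3-(2,4-dibromo-6-nitrophenyl)-2-oxopropanoate F1. Alkaline H2O2 should cleave it oxidatively to (2,4-dibromo-6-nitrophenyl)acetic acid F2. Fe in hot AcOH should reduce the nitro group and close the lactam to 4,6-dibromo-1,3-dihydro-2H-indol-2-one F3. POBr3 with imidazole in 1,2-dichloroethane at 80 °C should convert the lactam into 2-bromoindole 10, which re-enters at step 9.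

**Step 7.** The new benzylic bromide may alkylate triphenylphosphine. On concentration, the isocyanide carbon may be alkylated by the benzylic bromide of another molecule, which would start an ionic oligomerization before the radical step. The fallback sets out from 7 and comes back at 8. It separates activation from bromide delivery and keeps phosphine out of the flask. MsCl and Et3N in CH2Cl2 at −20 °C should give (2,4-dibromo-6-isocyanophenyl)methyl methanesulfonate F4. LiBr in acetone at 0 °C should displace the sulfonate to give 8, which is carried into step 8 as a solution after a solvent switch.

**Step 6.** The alkoxide freed by transesterification may add to the neighbouring isocyanide carbon and close a six-membered cyclic imidate. The fallback sets out from 5 and comes back at 8, so the free isocyano alcohol never appears. K2CO3 in MeOH should deacetylate 5 to N-[3,5-dibromo-2-(hydroxymethyl)phenyl]formamide F5. TBSCl and imidazole should give N-[3,5-dibromo-2-({[tert-butyl(dimethyl)silyl]oxy}methyl)phenyl]formamide F6. POCl3 and Et3N should dehydrate it to tert-butyl[(2,4-dibromo-6-isocyanophenyl)methoxy]dimethylsilane F7. Ph3PBr2 in CH2Cl2 at 0 °C should convert the silyl ether directly into bromide 8.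

**Step 3.** The freshly formed amino group may take the acetyl group from the neighbouring benzylic oxygen (O-to-N acyl migration), or the ester may be partly lost in the acidic medium. The fallback sets out from 3 and comes back at 7. It carries the oxygen as a free alcohol through the reduction and lets the formylation protect it. K2CO3 in MeOH should give (2,4-dibromo-6-nitrophenyl)methanol F8. Fe in AcOH and EtOH should give (2-amino-4,6-dibromophenyl)methanol F9. Excess acetic formic anhydride with pyridine should formylate both nitrogen and oxygen to (2,4-dibromo-6-formamidophenyl)methyl formate F10. POCl3 and Et3N should give (2,4-dibromo-6-isocyanophenyl)methyl formate F11. KHCO3 in MeOH at −10 °C should remove the very labile formate and give 7.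

## Further compounds

F1 | step 8 | ethyl 3-(2,4-dibromo-6-nitrophenyl)-2-oxopropanoate | CCOC(=O)C(=O)Cc1c(Br)cc(Br)cc1[N+](=O)[O-]
F2 | step 8 | (2,4-dibromo-6-nitrophenyl)acetic acid | OC(=O)Cc1c(Br)cc(Br)cc1[N+](=O)[O-]
F3 | step 8 | 4,6-dibromo-1,3-dihydro-2H-indol-2-one | O=C1Cc2c(Br)cc(Br)cc2N1
F4 | step 7 | (2,4-dibromo-6-isocyanophenyl)methyl methanesulfonate | CS(=O)(=O)OCc1c(Br)cc(Br)cc1[N+]#[C-]
F5 | step 6 | N-[3,5-dibromo-2-(hydroxymethyl)phenyl]formamide | OCc1c(Br)cc(Br)cc1NC=O
F6 | step 6 | N-[3,5-dibromo-2-({[tert-butyl(dimethyl)silyl]oxy}methyl)phenyl]formamide | CC(C)(C)[Si](C)(C)OCc1c(Br)cc(Br)cc1NC=O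
F7 | step 6 | tert-butyl[(2,4-dibromo-6-isocyanophenyl)methoxy]dimethylsilane | CC(C)(C)[Si](C)(C)OCc1c(Br)cc(Br)cc1[N+]#[C-]
F8 | step 3 | (2,4-dibromo-6-nitrophenyl)methanol | OCc1c(Br)cc(Br)cc1[N+](=O)[O-]
F9 | step 3 | (2-amino-4,6-dibromophenyl)methanol | Nc1cc(Br)cc(Br)c1CO
F10 | step 3 | (2,4-dibromo-6-formamidophenyl)methyl formate | O=COCc1c(Br)cc(Br)cc1NC=O
F11 | step 3 | (2,4-dibromo-6-isocyanophenyl)methyl formate | O=COCc1c(Br)cc(Br)cc1[N+]#[C-]
A1 | alternative 1 | methyl (5-bromopyridazin-3-yl)(4-bromobut-3-yn-1-yl)carbamate | COC(=O)N(CCC#CBr)c1cc(Br)cnn1
A2 | alternative 1 | methyl 4,6-dibromoindoline-1-carboxylate | COC(=O)N1CCc2c(Br)cc(Br)cc21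
A3 | alternative 2 | N-[3,5-dibromo-2-(2,2-dibromoethenyl)phenyl]-4-methylbenzenesulfonamide | Cc1ccc(cc1)S(=O)(=O)Nc1cc(Br)cc(Br)c1C=C(Br)Br
A4 | alternative 2 | 2,4,6-tribromo-1-(4-methylbenzenesulfonyl)-1H-indole | Cc1ccc(cc1)S(=O)(=O)n1c(Br)cc2c(Br)cc(Br)cc21
A5 | alternative 3 | 2,4-dibromobenzaldehyde | O=Cc1ccc(Br)cc1Br
A6 | alternative 3 | ethyl azidoacetate | CCOC(=O)CN=[N+]=[N-]
A7 | alternative 3 | ethyl (2Z)-2-azido-3-(2,4-dibromophenyl)prop-2-enoate | CCOC(=O)/C(N=[N+]=[N-])=C/c1ccc(Br)cc1Br
A8 | alternative 3 | ethyl 4,6-dibromo-1H-indole-2-carboxylate | CCOC(=O)c1cc2c(Br)cc(Br)cc2[nH]1
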